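The numbers in the tables were generated by integration on assumed constants.

**Coupling partner.** The oak yield over the elm yield at 30.0 min is 1.63, and the oak equivalents over the elm equivalents are 1.50. The logarithm of the first ratio over the logarithm of the second gives 1.21. This is the partner order, the apparent reaction order in coupling partner at a fixed time and fixed other charges. It is a reading, since each yield scatters by 2 percentage points.

| flask | substrate | coupling partner | capture agent | remark | time |
|---|---|---|---|---|---|
| elm | 1 M | 1 equiv | 0.050 M | run made earlier |  |
| oak | 1 M | 1.5 equiv | 0.050 M | run made earlier |  |
| flask | 1.0 M | 2.00 equiv | 0.0500 M |  | 30 min |

| elm: time / min | elm: double product / % | oak: time / min | oak: double product / % |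
|---|---|---|---|
| 8.00 | 3 | 8.00 | 10 |
| 10.0 | 9 | 10.0 | 9 |
| 12.0 | 8 | 12.0 | 17 |
| 15.0 | 11 | 15.0 | 23 |
| 25.0 | 15 | 25.0 | 27 |
| 30.0 | 19 | 30.0 | 31 |

(standard deviation of a reading: 2 percentage points)

- amounts and yields of double product count crystals too
- given per volume of solution although it is solid: crystals
- the analysis behind the earlier runs scatters by 2 percentage points, standard deviation
- candidate steps: single product + capture agent -> trapped intermediate; coupling partner + single product -> double product; coupling partner + double product -> tris adduct; coupling partner + tris adduct -> tetra adduct; crystals <-> double product; substrate + coupling partner -> single product

- time up to 30 min at which double product stands highest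
- the amount of double product, in percent of the substrate charged, at that time

**Fixed charges.** Substrate and capture agent are charged alike in elm, oak and this flask, so neither enters the reckoning.

**Reaction time.** Both runs gain 4 points between 25.0 min and 30.0 min, against a scatter of 2 points. The reckoning therefore places the peak at the longest time allowed, 30 min.

**Own reckoning.** Moving from oak to 2.00 equiv multiplies the oak yield by the equivalents ratio raised to the partner order. This gives 43.9 % of the charge.

**The result.** The forecast gives 43 % at 30 min, seeing “no sign of a maximum”. The flask gives 44.6 % at 30.0 min, which is 0.70 points from the reckoning.

    single product + capture agent → trapped intermediate (k = 0.440 /M/min)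
    coupling partner + single product → double product (k = 0.0800 /M/min)
    coupling partner + double product → tris adduct (k = 0.0590 /M/min)
    coupling partner + tris adduct → tetra adduct (k = 0.0150 /M/min)
    crystals ⇌ double product, rate k5*(cs5 - [double product]) while solid is left; crystals form when [double product] > cs5 (solubility = 46.0 mM, k = 6.20 /min)
    substrate + coupling partner → single product (k = 0.0430 /M/min)

**Low partner.** A neighbouring flask differs in one setting, with 0.500 equiv of coupling partner, and is read at 30.0 min. Its charge lies below both runs, so the partner order is carried downward from elm. That reckoning gives 8.23 % of the charge as double product. The neighbouring flask gives 6.21 %, a gap of 2 points. In that flask the coupling partner keeps 24.3 % of its own charge. Substrate in that flask stands at 70.6 % of the charge, more than double product.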